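The target is split at the ester into 4-hydroxy-3,5-diprenylbenzoic acid and (R)-terpinen-4-ol. The cyclohexene ring of the alcohol (p-menthane numbering) would have a mirror plane through the carbinol carbon C4 and C1 if the C1=C2 double bond were absent. C4 can therefore be made stereogenic by desymmetrisation. An achiral 3-isopropyl-3-silyloxycyclobutanone takes up 1-trimethylsilylpropyne under chiral zerovalent nickel catalysis. One enantiotopic C(O)–CH2 bond is cut and the ring bonds C2–C3 and C1–C6 form at once, which builds the six-membered ring and sets C4. Carbonyl oxygen and silicon are then erased by two successive allylic transpositions that return the alkene to its place.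

Key step: step 4

Assumption: the sense of induction of the nickel–phosphoramidite catalyst cannot be predicted with confidence. Whichever ligand antipode leads to the (R) series is meant in step 4, and this is to be checked at compound 14 by chiral GC against enantiomerically defined terpinen-4-ol.

Step 1
Reactants: 1 3-methylbutan-2-one
Product: 2 triethyl[(3-methylbut-1-en-2-yl)oxy]silane
Conditions: LiN(iPr)2, THF, −78 °C; then Et3SiCl, −78 °C to rt
Reagents that add atoms: chlorotriethylsilane, CC[Si](Cl)(CC)CC
Why: Kinetic silyl enol ether formation, in which the hindered amide base removes a proton from the free methyl group rather than from the isopropyl methine and O-silylation traps the terminal enolate.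

Step 2
Reactants: 2 triethyl[(3-methylbut-1-en-2-yl)oxy]silane
Product: 3 rac-2,2-dichloro-3-(propan-2-yl)-3-(triethylsilyloxy)cyclobutan-1-one
Conditions: Cl2CHCOCl, Et3N (slow addition), hexane, 0 °C to rt
Reagents that add atoms: dichloroacetyl chloride, O=C(Cl)C(Cl)Cl
Why: Ketene–alkene [2+2] cycloaddition, in which the nucleophilic CH2 terminus of the enol ether attacks the central ketene carbon so that C=O lies next to CH2 and CCl2 next to the oxygenated carbon; the racemic stereocentre disappears in step 3.

Step 3
Reactants: 3 rac-2,2-dichloro-3-(propan-2-yl)-3-(triethylsilyloxy)cyclobutan-1-one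
Product: 4 3-(propan-2-yl)-3-(triethylsilyloxy)cyclobutan-1-one (achiral)
Conditions: Zn dust, NH4Cl, MeOH, rt
Reagents that add atoms: none
Why: Reductive dehalogenation of an α,α-dichloroketone with zinc, as in the standard route to 3-alkoxycyclobutanones, where the zinc enolates are protonated in the protic medium before they can expel the β-silyloxy group.

Step 4
Reactants: 4 3-(propan-2-yl)-3-(triethylsilyloxy)cyclobutan-1-one; 5 trimethyl(prop-1-yn-1-yl)silane
Product: 8 (5R)-2-methyl-5-(propan-2-yl)-5-(triethylsilyloxy)-3-(trimethylsilyl)cyclohex-2-en-1-one, via spiro oxanickelacyclopentene 6 (not isolated), via seven-membered nickelacycle 7 (not isolated)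
Conditions: Ni(cod)2 (10 mol %), BINOL-derived phosphoramidite bearing an N,N-bis(1-phenylethyl)amino group (20 mol %; the diastereomer with both benzylic centres opposite in descriptor to the axis, in the handedness that delivers (R)-8), 5 (3 equiv), toluene, 90 °C, sealed tube
Reagents that add atoms: none
Why: Proposed new method: zerovalent nickel couples the C=O group of 4 and the alkyne oxidatively to the spiro oxanickelacyclopentene 6 (this makes the bond from the carbonyl carbon to the methyl-bearing alkyne carbon), strain-driven β-carbon elimination of one of the two enantiotopic ring C–CH2 bonds gives the seven-membered nickelacycle 7, and C(sp3)–C(sp2) reductive elimination makes the bond from that CH2 to the silyl-bearing carbon. The closest known reaction types are the racemic Ni(cod)2/PCy3-catalysed intermolecular insertion of internal alkynes into 3,3-disubstituted cyclobutanones and the enantioselective nickel–phosphoramidite-catalysed intramolecular alkene insertion into such ketones, and what is new is the enantioselective intermolecular variant on a 3-silyloxy substrate. The six-membered ring closes as a formal [4+2] two-carbon ring expansion whose ring-closing event is the reductive elimination from 7. The only stereocentre, the carbinol carbon, is not itself touched and becomes stereogenic when the chiral ligand on nickel decides which of the two enantiotopic C–C bonds migrates. The regioselectivity needed (methyl next to C=O, silicon next to CH2) is secured by the known preference of 1-silylalkynes to place the silyl-bearing carbon on nickel in the oxidative cyclisation, as in nickel-catalysed aldehyde–alkyne reductive coupling. β-Hydride elimination from 7 is excluded because the β-carbon is quaternary, and a silyl ether instead of the aroyloxy group is carried here so that β-oxygen elimination is disfavoured.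

Step 5
Reactants: 8 (5R)-2-methyl-5-(propan-2-yl)-5-(triethylsilyloxy)-3-(trimethylsilyl)cyclohex-2-en-1-one
Product: 9 N-tosylhydrazone of 8
Conditions: TsNHNH2, pyridinium p-toluenesulfonate (cat.), THF–EtOH, 40 °C
Reagents that add atoms: p-toluenesulfonyl hydrazide, Cc1ccc(cc1)S(=O)(=O)NN
Why: Tosylhydrazone formation by condensation, known for similarly hindered cyclohexenones such as isophorone, in a weakly acidic medium that leaves both silyl groups and the β-silyloxy ketone motif intact.

Step 6
Reactants: 9 N-tosylhydrazone of 8
Product: 12 trimethyl[(5R)-2-methyl-5-(propan-2-yl)-5-(triethylsilyloxy)cyclohex-2-en-1-yl]silane (C1 epimers), via N-boryl allylic tosylhydrazine 10 (not isolated), via allylic diazene 11 (not isolated)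
Conditions: catecholborane, CHCl3, −10 to 0 °C; then NaOAc·3H2O, reflux
Reagents that add atoms: none
Why: Reduction of an α,β-unsaturated tosylhydrazone with alkene transposition (allylic diazene rearrangement), in which 1,2-hydroboration of C=N, acetate-induced loss of sulfinate and retro-ene loss of N2 deliver hydrogen to the silyl-bearing carbon and move the C=C to the former carbonyl carbon; the resulting allylsilane has a new C–Si stereocentre that is irrelevant because step 7 destroys it.

Step 7
Reactants: 12 trimethyl[(5R)-2-methyl-5-(propan-2-yl)-5-(triethylsilyloxy)cyclohex-2-en-1-yl]silane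
Product: 14 (R)-terpinen-4-ol [(1R)-4-methyl-1-(propan-2-yl)cyclohex-3-en-1-ol], via terpinenyl triethylsilyl ether 13 (not isolated)
Conditions: TsOH·H2O (cat.), CH2Cl2–MeOH, 0 °C to rt
Reagents that add atoms: none
Why: Protodesilylation of an allylsilane (SE2′), in which the proton adds to the CH= terminus (the former carbonyl carbon) to give a tertiary β-silyl cation and loss of silicon returns the alkene to the two former alkyne carbons; the same acid then methanolyses the O–SiEt3 bond without breaking the carbinol C–O bond.

Step 8
Reactants: 15 4-iodophenol; 16 1-bromo-3-methylbut-2-ene (prenyl bromide)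
Product: 17 4-iodo-2,6-bis(3-methylbut-2-en-1-yl)phenol
Conditions: KOH, H2O, 16 (2.5 equiv), rt
Reagents that add atoms: none
Why: ortho-C-alkylation of a phenoxide in water, where hydrogen bonding shields the oxygen so that SN2 attack on prenyl bromide comes from both ortho carbons while iodine blocks the para position.

Step 9
Reactants: 17 4-iodo-2,6-bis(3-methylbut-2-en-1-yl)phenol
Product: 18 tert-butyl[4-iodo-2,6-bis(3-methylbut-2-en-1-yl)phenoxy]dimethylsilane
Conditions: TBSCl, imidazole, DMF, 40 °C
Reagents that add atoms: tert-butylchlorodimethylsilane, CC(C)(C)[Si](C)(C)Cl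
Why: Imidazole-promoted O-silylation, feasible because the two ortho substituents are primary CH2 groups, gives a phenol protecting group that can later be removed without acid.

Step 10
Reactants: 18 tert-butyl[4-iodo-2,6-bis(3-methylbut-2-en-1-yl)phenoxy]dimethylsilane
Product: 20 4-(tert-butyldimethylsilyloxy)-3,5-bis(3-methylbut-2-en-1-yl)benzoic acid, via aryllithium 19 (not isolated)
Conditions: n-BuLi, THF, −78 °C; CO2 (g); then cold 1 M HCl
Reagents that add atoms: carbon dioxide, O=C=O
Why: Iodine–lithium exchange followed by carboxylation, fast at −78 °C so that the doubly activated ArCH2 protons and the aryl silyl ether are not attacked.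

Step 11
Reactants: 20 4-(tert-butyldimethylsilyloxy)-3,5-bis(3-methylbut-2-en-1-yl)benzoic acid; 14 (R)-terpinen-4-ol
Product: 23 (1R)-4-methyl-1-(propan-2-yl)cyclohex-3-en-1-yl 4-(tert-butyldimethylsilyloxy)-3,5-bis(3-methylbut-2-en-1-yl)benzoate, via aroyl chloride 21 (not isolated), via lithium terpinen-4-olate 22 (not isolated)
Conditions: 20, 1-chloro-N,N,2-trimethylprop-1-en-1-amine, CH2Cl2, 0 °C to rt; separately 14, n-BuLi, THF, −78 to 0 °C; combine, 0 to 40 °C
Reagents that add atoms: none
Why: Acylation of a lithium tert-alkoxide with an acid chloride, the standard esterification of hindered tertiary alcohols, where the α-chloroenamine makes the chloride without free HCl so the prenyl groups survive and the configuration is kept because the carbinol C–O bond is never broken.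

Step 12
Reactants: 23 (1R)-4-methyl-1-(propan-2-yl)cyclohex-3-en-1-yl 4-(tert-butyldimethylsilyloxy)-3,5-bis(3-methylbut-2-en-1-yl)benzoate
Product: 24 (1R)-4-methyl-1-(propan-2-yl)cyclohex-3-en-1-yl 4-hydroxy-3,5-bis(3-methylbut-2-en-1-yl)benzoate (target)
Conditions: Bu4NF, AcOH, THF, 0 °C
Reagents that add atoms: none
Why: Fluoride-induced cleavage of an aryl silyl ether under buffered, acid-free conditions, which avoids chroman formation from the ortho-prenylphenol and ionisation of the tertiary ester.

Compound list
1 | 3-methylbutan-2-one | CC(=O)C(C)C | starting material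
2 | triethyl[(3-methylbut-1-en-2-yl)oxy]silane | C=C(O[Si](CC)(CC)CC)C(C)C | intermediate
3 | rac-2,2-dichloro-3-(propan-2-yl)-3-(triethylsilyloxy)cyclobutan-1-one | O=C1CC(O[Si](CC)(CC)CC)(C(C)C)C1(Cl)Cl | intermediate
4 | 3-(propan-2-yl)-3-(triethylsilyloxy)cyclobutan-1-one | O=C1CC(O[Si](CC)(CC)CC)(C(C)C)C1 | intermediate
5 | trimethyl(prop-1-yn-1-yl)silane | CC#C[Si](C)(C)C | starting material
6 | spiro oxanickelacyclopentene (ligand on nickel omitted) | CC[Si](CC)(CC)OC1(C(C)C)CC2(C1)O[Ni]C([Si](C)(C)C)=C2C | intermediate
7 | seven-membered nickelacycle (ligand on nickel omitted) | CC[Si](CC)(CC)O[C@@]1(C(C)C)C[Ni]C([Si](C)(C)C)=C(C)C(=O)C1 | intermediate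
8 | (5R)-2-methyl-5-(propan-2-yl)-5-(triethylsilyloxy)-3-(trimethylsilyl)cyclohex-2-en-1-one | CC[Si](CC)(CC)O[C@@]1(C(C)C)CC([Si](C)(C)C)=C(C)C(=O)C1 | intermediate
9 | N-tosylhydrazone of 8 | CC[Si](CC)(CC)O[C@@]1(C(C)C)CC([Si](C)(C)C)=C(C)C(=NNS(=O)(=O)c2ccc(C)cc2)C1 | intermediate
10 | N-(1,3,2-benzodioxaborol-2-yl) allylic tosylhydrazine | CC[Si](CC)(CC)O[C@@]1(C(C)C)CC([Si](C)(C)C)=C(C)C(N(B2Oc3ccccc3O2)NS(=O)(=O)c2ccc(C)cc2)C1 | intermediate
11 | allylic diazene | CC[Si](CC)(CC)O[C@@]1(C(C)C)CC([Si](C)(C)C)=C(C)C(N=N)C1 | intermediate
12 | trimethyl[(5R)-2-methyl-5-(propan-2-yl)-5-(triethylsilyloxy)cyclohex-2-en-1-yl]silane (C1 epimers) | CC[Si](CC)(CC)O[C@@]1(C(C)C)CC([Si](C)(C)C)C(C)=CC1 | intermediate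
13 | triethyl{[(1R)-4-methyl-1-(propan-2-yl)cyclohex-3-en-1-yl]oxy}silane | CC[Si](CC)(CC)O[C@@]1(C(C)C)CC=C(C)CC1 | intermediate
14 | (R)-terpinen-4-ol, (1R)-4-methyl-1-(propan-2-yl)cyclohex-3-en-1-ol | O[C@@]1(C(C)C)CC=C(C)CC1 | intermediate
15 | 4-iodophenol | Oc1ccc(I)cc1 | starting material
16 | 1-bromo-3-methylbut-2-ene | CC(C)=CCBr | starting material
17 | 4-iodo-2,6-bis(3-methylbut-2-en-1-yl)phenol | CC(C)=CCc1cc(I)cc(CC=C(C)C)c1O | intermediate
18 | tert-butyl[4-iodo-2,6-bis(3-methylbut-2-en-1-yl)phenoxy]dimethylsilane | CC(C)=CCc1cc(I)cc(CC=C(C)C)c1O[Si](C)(C)C(C)(C)C | intermediate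
19 | aryllithium from 18 | CC(C)=CCc1cc([Li])cc(CC=C(C)C)c1O[Si](C)(C)C(C)(C)C | intermediate
20 | 4-(tert-butyldimethylsilyloxy)-3,5-bis(3-methylbut-2-en-1-yl)benzoic acid | CC(C)=CCc1cc(C(=O)O)cc(CC=C(C)C)c1O[Si](C)(C)C(C)(C)C | intermediate
21 | 4-(tert-butyldimethylsilyloxy)-3,5-bis(3-methylbut-2-en-1-yl)benzoyl chloride | CC(C)=CCc1cc(C(=O)Cl)cc(CC=C(C)C)c1O[Si](C)(C)C(C)(C)C | intermediate
22 | lithium (R)-terpinen-4-olate | [Li]O[C@@]1(C(C)C)CC=C(C)CC1 | intermediate
23 | (1R)-4-methyl-1-(propan-2-yl)cyclohex-3-en-1-yl 4-(tert-butyldimethylsilyloxy)-3,5-bis(3-methylbut-2-en-1-yl)benzoate | CC(C)=CCc1cc(C(=O)O[C@@]2(C(C)C)CC=C(C)CC2)cc(CC=C(C)C)c1O[Si](C)(C)C(C)(C)C | intermediate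
24 | (1R)-4-methyl-1-(propan-2-yl)cyclohex-3-en-1-yl 4-hydroxy-3,5-bis(3-methylbut-2-en-1-yl)benzoate | CC(C)=CCc1cc(C(=O)O[C@@]2(C(C)C)CC=C(C)CC2)cc(CC=C(C)C)c1O | target

Total step count: 12. Longest linear sequence: 9 steps (steps 1–7, 11 and 12).

Steps most likely to fail

1. Step 4 (Proposed new method). The chiral ligand may discriminate poorly between the two enantiotopic C–C bonds. It may also slow the oxidative cyclisation enough that alkyne oligomerisation or β-silyloxy elimination from the nickelacycle takes over. The fallback sets out from 4 and 5. The established achiral protocol (Ni(cod)2, PCy3, toluene, 100 °C) should give the racemic enone F1. This is resolved by preparative chromatography on a chiral stationary phase, with the enone chromophore used for detection. The (S)-enone F2 is set aside, and the (R)-enantiomer is compound 8, where the route is rejoined.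

2. Step 11. Attack of the very hindered tertiary alkoxide on an electron-rich aroyl chloride may be slow, so that silyl transfer from the phenol oxygen to the alkoxide competes. The fallback forms the aryl–C(=O) bond instead of the acyl–O bond. From 14, deprotonation to 22 and reaction with the small and very reactive 1,1'-carbonyldiimidazole (THF, 0 °C to rt) should give (R)-terpinen-4-yl imidazole-1-carboxylate F5. From 18, iodine–magnesium exchange (iPrMgCl·LiCl, THF, −20 to 0 °C) gives the arylmagnesium chloride F6. This adds to F5 with loss of imidazolide (ester synthesis from a Grignard reagent and an alkyl imidazolecarboxylate). The route is rejoined at 23, and step 10 is no longer needed.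

3. Step 6. Hydride delivery to the hindered C=N bond may be slow, or the material may decompose during the heating needed for sulfinate loss. The fallback generates the same diazene by substitution instead of reduction. From 8, Luche reduction (NaBH4, CeCl3·7H2O, MeOH, −20 °C) gives the allylic alcohol F3. Mitsunobu displacement with 2-nitrobenzenesulfonylhydrazide (PPh3, diethyl azodicarboxylate, THF, −30 °C) gives the N-allyl-N-sulfonylhydrazine F4. On warming to rt, F4 loses the sulfinic acid to give diazene 11 and then 12, where the route is rejoined. Step 5 is no longer needed.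

Further compounds
F1 | step 4 | rac-2-methyl-5-(propan-2-yl)-5-(triethylsilyloxy)-3-(trimethylsilyl)cyclohex-2-en-1-one | CC[Si](CC)(CC)OC1(C(C)C)CC([Si](C)(C)C)=C(C)C(=O)C1
F2 | step 4 | (5S)-2-methyl-5-(propan-2-yl)-5-(triethylsilyloxy)-3-(trimethylsilyl)cyclohex-2-en-1-one | CC[Si](CC)(CC)O[C@]1(C(C)C)CC([Si](C)(C)C)=C(C)C(=O)C1
F3 | step 6 | (5R)-2-methyl-5-(propan-2-yl)-5-(triethylsilyloxy)-3-(trimethylsilyl)cyclohex-2-en-1-ol | CC[Si](CC)(CC)O[C@@]1(C(C)C)CC([Si](C)(C)C)=C(C)C(O)C1
F4 | step 6 | N-[(5R)-2-methyl-5-(propan-2-yl)-5-(triethylsilyloxy)-3-(trimethylsilyl)cyclohex-2-en-1-yl]-2-nitrobenzenesulfonohydrazide | CC[Si](CC)(CC)O[C@@]1(C(C)C)CC([Si](C)(C)C)=C(C)C(N(N)S(=O)(=O)c2ccccc2[N+](=O)[O-])C1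
F5 | step 11 | (1R)-4-methyl-1-(propan-2-yl)cyclohex-3-en-1-yl 1H-imidazole-1-carboxylate | O=C(O[C@@]1(C(C)C)CC=C(C)CC1)n1ccnc1
F6 | step 11 | [4-(tert-butyldimethylsilyloxy)-3,5-bis(3-methylbut-2-en-1-yl)phenyl]magnesium chloride | CC(C)=CCc1cc([Mg]Cl)cc(CC=C(C)C)c1O[Si](C)(C)C(C)(C)C
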